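**Plan** (halimane numbering: ring A = C1–C5 and C10, ring B = C5–C10, side chain C11–C16, ester carbon C18)
- Enabling feature: the only unsaturation of ring A is C1=C10, flanked by C2 and C5. C4, next to C5, is quaternary and holds one CH3 and one CO2Me. Read backwards, this is the cyclohexene retron of a C5=C10–C1=C2 diene plus methyl methacrylate (C3=C4).
- Cuts, in order: the two acetates and the 14,15-acetonide; C4–C5 and C2–C3 together ([4+2]); C12–C13 (alkylcerium + methyl ketone); C10–C1 (vinyl coupling); C9–C11 (enolate alkylation); C8–CH3 (conjugate addition).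
- Forward: ring B is bought as 2-methylcyclohexenone and decorated, the side chain is joined at C12–C13, and ring A is closed last onto ring B.
- Stereochemistry: C8 comes from a chiral copper catalyst and C9 from alkylation anti to the C8 methyl. C14 comes from the chiral pool ((S)-glycerate acetonide) and C13 from Felkin–Anh addition next to C14. C5 and C4 come from the face (anti to the pseudoaxial C9 methyl) and the ester-endo orientation of the cycloaddition.

Key step: step 10

Assumption: the (R,S,S) antipode of the phosphoramidite is taken to give the 8R series, by analogy with its sense on cyclohex-2-enone; if the sense is reversed, the mirror-image ligand is used.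

Step 1
Reactants: 1 2-methylcyclohex-2-en-1-one
Product: 3 {[(3R)-2,3-dimethylcyclohex-1-en-1-yl]oxy}trimethylsilane, via dimethylaluminium enolate 2 (not isolated)
Conditions: Me3Al (1.5 equiv), Cu(OTf)2 (2 mol %), (R,S,S)-phosphoramidite from BINOL and bis(1-phenylethyl)amine (4 mol %), Et2O, −30 °C; then Me3SiOTf, −30 → 0 °C
Reagents that add atoms: trimethylaluminium C[Al](C)C; trimethylsilyl triflate C[Si](C)(C)OS(=O)(=O)C(F)(F)F
Why: Copper-catalysed asymmetric conjugate addition of Me3Al, a known way to methylate α-substituted cyclohexenones, sets C8 (R) through the chiral phosphoramidite–copper complex, and silyl triflate trapping of the aluminium enolate stores the tetrasubstituted C9=C10 enolate regiochemistry.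

Step 2
Reactants: 3 {[(3R)-2,3-dimethylcyclohex-1-en-1-yl]oxy}trimethylsilane; 4 tert-butyl bromoacetate
Product: 6 tert-butyl 2-[(1S,6R)-1,6-dimethyl-2-oxocyclohexyl]acetate, via lithium enolate 5 (not isolated)
Conditions: MeLi (1.05 equiv), THF, 0 °C → rt; DMPU, then 4, −78 → −20 °C
Reagents that add atoms: none
Why: Methyllithium cleavage of the silyl enol ether gives the regiodefined lithium enolate, whose SN2 alkylation occurs on the face opposite the C8 methyl (held pseudoaxial by A(1,2) strain with the C9 methyl), so the acetate arm ends up trans to the C8 methyl and quaternary C9 is set as S.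

Step 3
Reactants: 6 tert-butyl 2-[(1S,6R)-1,6-dimethyl-2-oxocyclohexyl]acetate
Product: 8 tert-butyl 2-[(1S,6R)-1,6-dimethyl-2-{[(trifluoromethyl)sulfonyl]oxy}cyclohex-2-en-1-yl]acetate, via potassium enolate 7 (not isolated)
Conditions: KN(SiMe3)2, THF, −78 °C; PhNTf2, −78 → 0 °C
Reagents that add atoms: N-phenylbis(trifluoromethanesulfonimide) O=S(=O)(N(c1ccccc1)S(=O)(=O)C(F)(F)F)C(F)(F)F
Why: Because C9 is quaternary the ketone can enolise only toward C5, and the amide base removes the more acidic ketone α-proton rather than the neopentyl ester α-protons before O-sulfonylation (enol triflate formation).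

Step 4
Reactants: 8 tert-butyl 2-[(1S,6R)-1,6-dimethyl-2-{[(trifluoromethyl)sulfonyl]oxy}cyclohex-2-en-1-yl]acetate
Product: 9 tert-butyl 2-[(1S,6R)-2-ethenyl-1,6-dimethylcyclohex-2-en-1-yl]acetate
Conditions: CH2=CHSnBu3, Pd(PPh3)4 (5 mol %), LiCl (3 equiv), THF, reflux
Reagents that add atoms: tributyl(vinyl)stannane C=C[Sn](CCCC)(CCCC)CCCC
Why: Stille coupling of a cyclohexenyl triflate with a vinylstannane under zerovalent palladium and LiCl is the classical entry to 1-vinylcyclohexenes, tolerates the neighbouring quaternary carbon and the tert-butyl ester, and touches no stereocentre.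

Step 5
Reactants: 9 tert-butyl 2-[(1S,6R)-2-ethenyl-1,6-dimethylcyclohex-2-en-1-yl]acetate
Product: 10 2-[(1S,6R)-2-ethenyl-1,6-dimethylcyclohex-2-en-1-yl]ethan-1-ol
Conditions: LiAlH4, Et2O, 0 °C → rt
Reagents that add atoms: none
Why: Hydride reduction takes the ester to the primary alcohol and leaves the unactivated diene untouched.

Step 6
Reactants: 10 2-[(1S,6R)-2-ethenyl-1,6-dimethylcyclohex-2-en-1-yl]ethan-1-ol
Product: 11 (5R,6S)-1-ethenyl-6-(2-iodoethyl)-5,6-dimethylcyclohex-1-ene
Conditions: I2, PPh3, imidazole, CH2Cl2, 0 °C, dark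
Reagents that add atoms: iodine II
Why: The Appel-type iodination runs under nearly neutral conditions by SN2 displacement of the alkoxyphosphonium ion at primary C12, which spares the acid-sensitive diene.

Step 7
Reactants: 12 methyl (4S)-2,2-dimethyl-1,3-dioxolane-4-carboxylate
Product: 13 (4S)-N-methoxy-N,2,2-trimethyl-1,3-dioxolane-4-carboxamide
Conditions: MeNH(OMe)·HCl, i-PrMgCl, THF, −20 °C
Reagents that add atoms: N,O-dimethylhydroxylamine hydrochloride CNOC.Cl
Why: Aminolysis of the ester by the magnesium amide of N,O-dimethylhydroxylamine at low temperature gives the N-methoxy-N-methylamide without epimerising the α-alkoxy centre C14.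

Step 8
Reactants: 13 (4S)-N-methoxy-N,2,2-trimethyl-1,3-dioxolane-4-carboxamide
Product: 14 1-[(4S)-2,2-dimethyl-1,3-dioxolan-4-yl]ethan-1-one
Conditions: MeMgBr, THF, −78 → 0 °C
Reagents that add atoms: methylmagnesium bromide C[Mg]Br
Why: In the Weinreb ketone synthesis the chelated tetrahedral adduct persists until work-up, so only one methyl group is delivered and C14 keeps its S configuration.

Step 9
Reactants: 11 (5R,6S)-1-ethenyl-6-(2-iodoethyl)-5,6-dimethylcyclohex-1-ene; 14 1-[(4S)-2,2-dimethyl-1,3-dioxolan-4-yl]ethan-1-one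
Product: 17 (2R)-2-[(4S)-2,2-dimethyl-1,3-dioxolan-4-yl]-4-[(1S,6R)-2-ethenyl-1,6-dimethylcyclohex-2-en-1-yl]butan-2-ol, via alkyllithium 15 (not isolated), via alkylcerium dichloride 16 (not isolated)
Conditions: t-BuLi (2.0 equiv), Et2O–pentane, −78 °C; anhydrous CeCl3, THF, −78 °C; then 14, −78 °C
Reagents that add atoms: none
Why: Iodine–lithium exchange at −78 °C outruns attack of t-BuLi on the diene and any carbolithiation, transmetalation to the weakly basic organocerium suppresses enolisation of 14, and the 1,2-addition follows the polar Felkin–Anh model (C14–O bond anti to incoming C12, the acetal oxygen being a poor chelator) to give the 13,14-anti, 13R carbinol.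

Step 10
Reactants: 17 (2R)-2-[(4S)-2,2-dimethyl-1,3-dioxolan-4-yl]-4-[(1S,6R)-2-ethenyl-1,6-dimethylcyclohex-2-en-1-yl]butan-2-ol; 18 methyl methacrylate
Product: 20 methyl (1S,5S,6R,8aR)-5-{(3R)-3-[(4S)-2,2-dimethyl-1,3-dioxolan-4-yl]-3-hydroxybutyl}-1,5,6-trimethyl-1,2,3,5,6,7,8,8a-octahydronaphthalene-1-carboxylate, via aluminium alkoxide 19 (not isolated)
Conditions: Me2AlCl (3 equiv), 18 (5 equiv), CH2Cl2, −40 → 0 °C
Reagents that add atoms: none
Why: One equivalent of Me2AlCl is spent on the C13 hydroxyl (methane leaves, alkoxide 19 results) and the rest binds the carbonyl oxygen of 18, whose lowered LUMO then meets the diene HOMO in a concerted but asynchronous normal-demand Diels–Alder reaction with C2–C3 bonding ahead of C4–C5 bonding, the closest known reaction type being the aluminium-promoted cycloaddition of 1-vinylcyclohexenes to acrylates and methacrylates. Ring A closes as a six-membered ring by intermolecular suprafacial [4+2] cycloaddition through a boat-like transition state, and the surviving alkene can only lie between the former inner diene carbons, C1=C10. The regiochemistry needed (C4 to C5, C3 to C2) is secured by the unsubstituted vinyl terminus C2, which carries the largest HOMO coefficient and the least hindrance and therefore pairs with the electrophilic β-carbon C3. C5 is controlled by the ring B half-chair: the equatorial C8 methyl places the cis C9 methyl pseudoaxial on the α face, so 18 approaches the β face, which shows only hydrogens, and H5 is pushed to the α side (5R). C4 is controlled by the endo orientation of the aluminium-bound ester above C10–C1, which puts CO2Me trans and the C4 methyl cis to H5 (4S); this is the weakest element because the α-methyl group competes for the endo position, and low temperature plus a strong Lewis acid are used to favour it. The quaternary C9 also helps reactivity, since it destabilises the s-trans rotamer of the vinyl group and keeps the diene s-cis.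

Step 11
Reactants: 20 methyl (1S,5S,6R,8aR)-5-{(3R)-3-[(4S)-2,2-dimethyl-1,3-dioxolan-4-yl]-3-hydroxybutyl}-1,5,6-trimethyl-1,2,3,5,6,7,8,8a-octahydronaphthalene-1-carboxylate
Product: 21 methyl (1S,5S,6R,8aR)-1,5,6-trimethyl-5-[(3R,4S)-3,4,5-trihydroxy-3-methylpentyl]-1,2,3,5,6,7,8,8a-octahydronaphthalene-1-carboxylate
Conditions: AcOH–H2O (4:1), 40 °C
Reagents that add atoms: none
Why: Mild aqueous acid hydrolyses the terminal isopropylidene acetal, whereas the hindered C1=C10 alkene, the tertiary carbinol and the neopentyl methyl ester are inert to acetic acid at this temperature.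

Step 12
Reactants: 21 methyl (1S,5S,6R,8aR)-1,5,6-trimethyl-5-[(3R,4S)-3,4,5-trihydroxy-3-methylpentyl]-1,2,3,5,6,7,8,8a-octahydronaphthalene-1-carboxylate
Product: 22 methyl (1S,5S,6R,8aR)-5-[(3R,4S)-4,5-diacetoxy-3-hydroxy-3-methylpentyl]-1,5,6-trimethyl-1,2,3,5,6,7,8,8a-octahydronaphthalene-1-carboxylate
Conditions: Ac2O (3 equiv), pyridine, rt
Reagents that add atoms: acetic anhydride CC(=O)OC(C)=O
Why: Acylation with Ac2O in pyridine esterifies the primary C15 and secondary C14 hydroxyls, whereas the tertiary C13 hydroxyl is too hindered to react without forcing catalysis.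

**Compound list**
1 | 2-methylcyclohex-2-en-1-one | CC1=CCCCC1=O | starting material
2 | dimethylaluminium (3R)-2,3-dimethylcyclohex-1-en-1-olate | C[Al](C)OC1=C(C)[C@H](C)CCC1 | intermediate
3 | {[(3R)-2,3-dimethylcyclohex-1-en-1-yl]oxy}trimethylsilane | C[Si](C)(C)OC1=C(C)[C@H](C)CCC1 | intermediate
4 | tert-butyl bromoacetate | CC(C)(C)OC(=O)CBr | starting material
5 | lithium (3R)-2,3-dimethylcyclohex-1-en-1-olate | [Li]OC1=C(C)[C@H](C)CCC1 | intermediate
6 | tert-butyl 2-[(1S,6R)-1,6-dimethyl-2-oxocyclohexyl]acetate | O=C1CCC[C@@H](C)[C@]1(C)CC(=O)OC(C)(C)C | intermediate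
7 | potassium (5R,6S)-6-(2-tert-butoxy-2-oxoethyl)-5,6-dimethylcyclohex-1-en-1-olate | [K]OC1=CCC[C@@H](C)[C@]1(C)CC(=O)OC(C)(C)C | intermediate
8 | tert-butyl 2-[(1S,6R)-1,6-dimethyl-2-{[(trifluoromethyl)sulfonyl]oxy}cyclohex-2-en-1-yl]acetate | O=S(=O)(OC1=CCC[C@@H](C)[C@]1(C)CC(=O)OC(C)(C)C)C(F)(F)F | intermediate
9 | tert-butyl 2-[(1S,6R)-2-ethenyl-1,6-dimethylcyclohex-2-en-1-yl]acetate | C=CC1=CCC[C@@H](C)[C@]1(C)CC(=O)OC(C)(C)C | intermediate
10 | 2-[(1S,6R)-2-ethenyl-1,6-dimethylcyclohex-2-en-1-yl]ethan-1-ol | C=CC1=CCC[C@@H](C)[C@]1(C)CCO | intermediate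
11 | (5R,6S)-1-ethenyl-6-(2-iodoethyl)-5,6-dimethylcyclohex-1-ene | C=CC1=CCC[C@@H](C)[C@]1(C)CCI | intermediate
12 | methyl (4S)-2,2-dimethyl-1,3-dioxolane-4-carboxylate | COC(=O)[C@H](COC1(C)C)O1 | starting material
13 | (4S)-N-methoxy-N,2,2-trimethyl-1,3-dioxolane-4-carboxamide | CON(C)C(=O)[C@H](COC1(C)C)O1 | intermediate
14 | 1-[(4S)-2,2-dimethyl-1,3-dioxolan-4-yl]ethan-1-one | CC(=O)[C@H](COC1(C)C)O1 | intermediate
15 | {2-[(1S,6R)-2-ethenyl-1,6-dimethylcyclohex-2-en-1-yl]ethyl}lithium | C=CC1=CCC[C@@H](C)[C@]1(C)CC[Li] | intermediate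
16 | dichloro{2-[(1S,6R)-2-ethenyl-1,6-dimethylcyclohex-2-en-1-yl]ethyl}cerium | C=CC1=CCC[C@@H](C)[C@]1(C)CC[Ce](Cl)Cl | intermediate
17 | (2R)-2-[(4S)-2,2-dimethyl-1,3-dioxolan-4-yl]-4-[(1S,6R)-2-ethenyl-1,6-dimethylcyclohex-2-en-1-yl]butan-2-ol | C=CC1=CCC[C@@H](C)[C@]1(C)CC[C@@](C)(O)[C@H](COC2(C)C)O2 | intermediate
18 | methyl methacrylate | C=C(C)C(=O)OC | starting material
19 | chloro(methyl)aluminium alkoxide of 17 (Al on O13) | C=CC1=CCC[C@@H](C)[C@]1(C)CC[C@@](C)(O[Al](C)Cl)[C@H](COC2(C)C)O2 | intermediate
20 | methyl (1S,5S,6R,8aR)-5-{(3R)-3-[(4S)-2,2-dimethyl-1,3-dioxolan-4-yl]-3-hydroxybutyl}-1,5,6-trimethyl-1,2,3,5,6,7,8,8a-octahydronaphthalene-1-carboxylate | COC(=O)[C@@]1(C)CCC=C2[C@H]1CC[C@@H](C)[C@]2(C)CC[C@@](C)(O)[C@H](COC3(C)C)O3 | intermediate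
21 | methyl (1S,5S,6R,8aR)-1,5,6-trimethyl-5-[(3R,4S)-3,4,5-trihydroxy-3-methylpentyl]-1,2,3,5,6,7,8,8a-octahydronaphthalene-1-carboxylate | COC(=O)[C@@]1(C)CCC=C2[C@H]1CC[C@@H](C)[C@]2(C)CC[C@@](C)(O)[C@H](CO)O | intermediate
22 | methyl (1S,5S,6R,8aR)-5-[(3R,4S)-4,5-diacetoxy-3-hydroxy-3-methylpentyl]-1,5,6-trimethyl-1,2,3,5,6,7,8,8a-octahydronaphthalene-1-carboxylate | COC(=O)[C@@]1(C)CCC=C2[C@H]1CC[C@@H](C)[C@]2(C)CC[C@@](C)(O)[C@H](COC(C)=O)OC(C)=O | target

Total step count: 12. Longest linear sequence: 10 (steps 1–6 and 9–12); steps 7 and 8 form the side branch.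

**Steps most likely to fail**

**Step 10.**
- Risk: the cycloaddition may be slow, because the bond between fully substituted C4 and C5 closes late. The α-methyl group may erode the ester-endo preference, the β-face preference may be incomplete, and the Lewis acid may attack the acetal.
- Fallback: it sets out from 17 and separates the making of the quaternary centre from the cycloaddition. Compound 17 is combined with methyl acrylate and Me2AlCl. In this pairing the carbonyl-endo rule is strong and only a tertiary C4 forms, giving the C4-demethyl ester (4-H α, ester β) F1.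
- Its ester enolate is made with excess LiN(i-Pr)2 in THF at −78 °C, with the C13 hydroxyl carried as its lithium alkoxide, and is then methylated with MeI. The electrophile should enter the exocyclic enolate from the equatorial α side, cis to the axial H5. This comes back to the route at 20.

**Step 9.**
- Risk: facial selectivity at the C13 carbonyl may be weak or reversed if the metal is chelated by O14. Ketone 14 may enolise, and the alkyllithium may add to the diene on warming.
- Fallback: it sets out from 11. It reverses the order in which the two carbon groups reach C13 and switches the control element from Felkin–Anh to chelation.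
- Alkyllithium 15 made from 11 is acylated with amide 13 to give 1-[(4S)-2,2-dimethyl-1,3-dioxolan-4-yl]-3-[(1S,6R)-2-ethenyl-1,6-dimethylcyclohex-2-en-1-yl]propan-1-one F2.
- MeMgBr in Et2O–CH2Cl2 at −78 °C then adds to the magnesium chelate formed between the ketone oxygen and O14, from the side of H14 (Cram chelate model). Because methyl and chain have exchanged roles, the chelate product is the same 13R carbinol, and the route is rejoined at 17.

**Step 2.**
- Risk: the acidic bromoacetate may transfer a proton to the hindered tetrasubstituted enolate. O-alkylation and eroded facial selectivity are also possible.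
- Fallback: it sets out from 3 and brings in the two-carbon arm as a masked three-carbon unit. Enolate 5 made from 3 is allylated with allyl bromide, a more reactive electrophile without acidic protons and with the same anti approach. This gives (2S,3R)-2,3-dimethyl-2-(prop-2-en-1-yl)cyclohexan-1-one F3.
- Ozonolysis (O3, CH2Cl2, −78 °C; Me2S) gives 2-[(1S,6R)-1,6-dimethyl-2-oxocyclohexyl]acetaldehyde F4.
- Pinnick oxidation (NaClO2, NaH2PO4, 2-methylbut-2-ene) gives 2-[(1S,6R)-1,6-dimethyl-2-oxocyclohexyl]acetic acid F5.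
- Addition of the acid to isobutene (catalytic H2SO4, CH2Cl2) comes back to the route at 6.

**Further compounds**
F1 | step 10 | methyl (1S,5S,6R,8aS)-5-{(3R)-3-[(4S)-2,2-dimethyl-1,3-dioxolan-4-yl]-3-hydroxybutyl}-5,6-dimethyl-1,2,3,5,6,7,8,8a-octahydronaphthalene-1-carboxylate | COC(=O)[C@H]1CCC=C2[C@H]1CC[C@@H](C)[C@]2(C)CC[C@@](C)(O)[C@H](COC3(C)C)O3
F2 | step 9 | 1-[(4S)-2,2-dimethyl-1,3-dioxolan-4-yl]-3-[(1S,6R)-2-ethenyl-1,6-dimethylcyclohex-2-en-1-yl]propan-1-one | C=CC1=CCC[C@@H](C)[C@]1(C)CCC(=O)[C@H](COC2(C)C)O2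
F3 | step 2 | (2S,3R)-2,3-dimethyl-2-(prop-2-en-1-yl)cyclohexan-1-one | O=C1CCC[C@@H](C)[C@]1(C)CC=C
F4 | step 2 | 2-[(1S,6R)-1,6-dimethyl-2-oxocyclohexyl]acetaldehyde | O=C1CCC[C@@H](C)[C@]1(C)CC=O
F5 | step 2 | 2-[(1S,6R)-1,6-dimethyl-2-oxocyclohexyl]acetic acid | O=C1CCC[C@@H](C)[C@]1(C)CC(=O)O
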